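Remark on the chemistry: the target has no stereocentre, and benzaldehyde 1, acetophenone 4 and alkynol 12 are taken as catalogue compounds.

## Analysis of the target

The target is an isoflavone, a 3-aryl-4H-chromen-4-one: ring A (C4a, C5 to C8, C8a) with hydroxyls on C5 and C7, the pyranone ring C (O1, C2–H, C3, C4=O), and ring B joined to ring C by the C3–C1' bond. There is no stereocentre and no hindered axis to control, so the problem is one of regiochemistry and functional-group tolerance. Ring B is the hard part: it carries five contiguous substituents, C1' (chromenone), C2' (OH), C3' (3-hydroxy-3-methylbutyl), C4' (OH) and C5' (OMe), only C6' bears hydrogen, and of its three oxygens two must end free and one methylated. The tertiary alcohol lies between the C2' and C4' phenols, and protic or Lewis acid would close it onto either oxygen as a 2,2-dimethylchromane; the four phenols must therefore be unmasked under neutral conditions that also spare the C5' methyl ether. A free C2'–OH can add to C2 of ring C (ring opening and reclosure to benzofuran isomers under base), and the C2'–OH/C5'–OMe pair is a para-alkoxyphenol that oxidises to a quinone, so ring B should stay O-protected until the end. The feature on which the strategy rests is the position of C1': it is para to O4' and ortho to O2', which makes ring B an exceptionally good 1,2-migrating group, and the simplest ring-B building block with all three oxygens in place is a benzaldehyde in which C1' already bears one carbon. In a chalcone made from that aldehyde ring B sits on the carbon that must become C2–H, so one 1,2-shift of ring B onto the neighbouring carbon (the future C3) creates the C3–C1' bond, turns the linear 1,3-diarylpropane skeleton into the branched isoflavone skeleton, and leaves the former aldehyde carbon at the oxidation level of C2.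

## Retrosynthetic reasoning

From 14 back to 13. The four free phenols are traced back to benzyl ethers and the saturated CH2–CH2 unit of the side chain to a triple bond. One neutral catalytic hydrogenation then does both jobs: it frees the phenols beside the tertiary alcohol without acid and cannot touch the C5' methyl ether. Benzyl is therefore the only protecting group in the route.

From 13 back to 11 and 12. The C3'–C(sp) bond is cut. The whole side chain, tertiary alcohol included, is then bought as 12 and attached by a Sonogashira coupling. It is attached only after the oxidative and acidic steps, which neither an alkyne nor a tertiary alcohol beside ring B would survive. The forward reaction has to couple at an iodide flanked by two benzyloxy groups.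

From 11 back to 9 (through 10). Ring C is opened at the O1–C2 bond and C2 is written as a dimethyl acetal. The forward reaction is an acid-catalysed acetal exchange with the ring-A phenol followed by loss of the second alkoxy group. It closes ring C and makes it aromatic.

From 9 back to 7 (through 8). This is the key disconnection. The C3–C1' bond (the C2–aryl bond of 9) is cut and ring B is returned to the neighbouring carbon, a retro-1,2-aryl shift, which gives chalcone 7 with ring B on Cβ. The cut is made here because a direct C3–C1' coupling would need a metal or halogen on C1' of a pentasubstituted, very electron-rich ring. The shift instead uses the C1'–C bond that the aldehyde already has, and the electron density at C1' that makes a coupling partner fragile is what drives the migration. The precursor 7 is a linear enone available by one condensation. The forward reaction has to oxidise by two electrons, move the aryl group rather than hydrogen or the phenol oxygen, and leave Cβ at the aldehyde oxidation level.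

From 7 back to 3 and 5 (through 6). The Cα=Cβ bond is cut by a retro-aldol condensation into two halves of equal size. The free hydroxyl of 5 is the future O1.

From 3 back to 2 and 1. The two benzyl ethers are removed, then the C3'–I bond. Aldehyde 1 already carries the C1' carbon and all three oxygens with the methyl group on the right one. Its C3 is the only ring carbon ortho to both hydroxyls, so the handle for the side chain can be placed by simple electrophilic iodination.

From 5 back to 4. Two benzyl ethers are removed. The forward reaction leaves the carbonyl-chelated hydroxyl free.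

## Alternatives that were turned down

Alternative 1: the textbook disconnection of the C3–C1' bond by Suzuki–Miyaura coupling. The forward key step would join 5,7-bis(benzyloxy)-3-iodo-4H-chromen-4-one A1 (two steps from 5) with the ring-B pinacol boronate A2, and hydrogenolysis would finish at 14. It was turned down on structure and step count.
- A2 needs boron on C1', the most electron-rich carbon of a pentasubstituted ring with an ortho-benzyloxy group. That pattern protodeboronates fastest under aqueous base, and the coupling must join two ortho-substituted carbons.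
- A2 cannot use the C1' carbon that 1 supplies. Ring B would have to be rebuilt from an arene without it, with the chain placed at C3' by metalation between two ether oxygens, then halogenation and borylation at C1'.
- In that metalation benzyl ethers compete by benzylic deprotonation, and acetal protecting groups would later need acid beside the tertiary alcohol.
- The count is about ten linear steps for one bond, which the chosen key step forms with no functional group at C1'.

Alternative 2: cut O1–C8a and C4–C4a together and make ring C by an aryne insertion. The forward key step would release the aryne from the ortho-silylaryl triflate A3 with fluoride in the presence of the 3-methoxy-2-arylacrylic acid A4.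
- The carboxylate oxygen should add to the aryne carbon remote from the flanking benzyloxy group (the future C8a).
- The aryl anion left next to that benzyloxy group (the future C4a) should take the acyl group in an anionic Fries-type shift.
- The phenoxide should close ring C by addition–elimination and give 11 in one operation. Insertion of arynes into the C–O bond of carboxylic acids, with ring closure for acrylic acids, is known chemistry.

It was turned down because it solves a problem this target does not have: ring A is the symmetric phloroglucinol pattern and needs no regiocontrol. A3 costs three steps and A4 four steps from 3 (one-carbon homologation, formylation, O-methylation, saponification), against the single condensation that turns 3 into 7. The push–pull acyl group of A4 is also a weak electrophile for the aryl anion, so plain O-arylation would compete.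

Alternative 3: build ring B on the chromenone by a Dötz benzannulation that forms the C5'–C6', C1'–C2' and C2'–C3' bonds. The forward key step would heat 3-ethynylchromenone A5 with the alkenyl(methoxy)carbene complex A6, (CO)5Cr=C(OMe)–C(OBn)=CH–CH2CH2C(CH3)2OBn.
- A carbonyl ligand becomes C2' with its free OH, and the carbene carbon becomes C5' with its OMe.
- The terminal alkyne places ring C on C1' beside the new OH and hydrogen on C6'.
- The alkenyl carbons become C4' (OBn) and C3' (chain).

On paper this sets all five substituents of ring B and the OH/OMe distinction of the para pair in one step. It was turned down on the precursors. A6 is an α-alkoxy-β-alkyl alkenyl carbene that needs about six steps, and A5 needs four steps from 5, so the route exceeds twelve steps with stoichiometric chromium. Electron-rich α-alkoxyalkenyl carbenes also tend to cyclise without carbonyl insertion, and the electrophilic C2 of A5 is exposed to the organochromium intermediates.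

Key step: step 5

## Route

Step 1
Reactants: 1 2,4-dihydroxy-5-methoxybenzaldehyde
Product: 2 2,4-dihydroxy-3-iodo-5-methoxybenzaldehyde
Conditions: NIS (1.05 equiv), MeCN, 0 °C to rt
Reagents that add atoms: N-iodosuccinimide, O=C1CCC(=O)N1I
Why: Electrophilic aromatic iodination; C3 is the only carbon ortho to both hydroxyls, C5 is blocked by the methoxy group, and C6 is meta to both hydroxyls and deactivated by the formyl group, so a single regioisomer is expected.

Step 2
Reactants: 2 2,4-dihydroxy-3-iodo-5-methoxybenzaldehyde
Product: 3 2,4-bis(benzyloxy)-3-iodo-5-methoxybenzaldehyde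
Conditions: BnBr (2.5 equiv), K2CO3 (3 equiv), DMF, 60 °C
Reagents that add atoms: benzyl bromide, BrCc1ccccc1
Why: Williamson ether synthesis on both phenols; benzyl is chosen because it is removed at the end by neutral hydrogenolysis that leaves the aryl methyl ether and the tertiary alcohol alone.

Step 3
Reactants: 4 1-(2,4,6-trihydroxyphenyl)ethanone
Product: 5 1-[2,4-bis(benzyloxy)-6-hydroxyphenyl]ethanone
Conditions: BnBr (2.05 equiv), K2CO3 (2.1 equiv), DMF, rt
Reagents that add atoms: benzyl bromide, BrCc1ccccc1
Why: Selective Williamson etherification; the para hydroxyl and one ortho hydroxyl react, while the last ortho hydroxyl stays locked in the hydrogen bond to the ketone and is the least nucleophilic site, a well-known selectivity of this acetophenone.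

Step 4
Reactants: 3 2,4-bis(benzyloxy)-3-iodo-5-methoxybenzaldehyde; 5 1-[2,4-bis(benzyloxy)-6-hydroxyphenyl]ethanone
Product: 7 (E)-1-[2,4-bis(benzyloxy)-6-hydroxyphenyl]-3-[2,4-bis(benzyloxy)-3-iodo-5-methoxyphenyl]prop-2-en-1-one, via aldol adduct 6 (not isolated)
Conditions: KOH (50% aq.), EtOH/THF, rt; cold dilute HCl work-up
Reagents that add atoms: none
Why: Claisen–Schmidt condensation; the enolate of 5 adds to the non-enolisable aldehyde 3 and aldol 6 loses water by E1cB to the thermodynamically favoured E-enone, while the aryl iodide and benzyl ethers are inert to aqueous base.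

Step 5
Reactants: 7 (E)-1-[2,4-bis(benzyloxy)-6-hydroxyphenyl]-3-[2,4-bis(benzyloxy)-3-iodo-5-methoxyphenyl]prop-2-en-1-one
Product: 9 1-[2,4-bis(benzyloxy)-6-hydroxyphenyl]-2-[2,4-bis(benzyloxy)-3-iodo-5-methoxyphenyl]-3,3-dimethoxypropan-1-one (racemic), via organothallium adduct 8 (not isolated)
Conditions: Tl(NO3)3·3H2O (1.2 equiv), MeOH/CH2Cl2 (3:1), rt
Reagents that add atoms: methanol, CO
Why: This is the thallium trinitrate oxidative rearrangement of a chalcone, the established oxidative route from 2'-hydroxychalcones to isoflavone precursors. Trivalent thallium adds to Cα of the enone while methanol adds anti to the benzylic Cβ, giving organothallium 8; ring B then migrates from Cβ to Cα through a phenonium ion with loss of monovalent thallium, and the methoxy-stabilised cation left at Cβ is trapped by methanol to give acetal 9. The step forms the C3–C1' bond of the target, breaks the old bond between C1' and the former aldehyde carbon, and leaves that carbon as an acetal at the oxidation level of C2; it closes no ring (ring C is closed in step 6). The one new stereocentre, C2 of 9, is formed racemic and needs no control because it becomes the sp2 carbon C3 in step 6. The selectivity needed is aryl migration over oxidative cyclisation through the ring-A phenol and over oxidation of the arenes; it is secured by ring B itself, whose ipso carbon C1' is para to O4' and ortho to O2' and should bridge the developing cation faster than the hydrogen-bonded phenol can attack. The C3' iodide, the benzyl ethers and the chelated phenol are expected to be inert to the oxidant at room temperature.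

Step 6
Reactants: 9 1-[2,4-bis(benzyloxy)-6-hydroxyphenyl]-2-[2,4-bis(benzyloxy)-3-iodo-5-methoxyphenyl]-3,3-dimethoxypropan-1-one
Product: 11 5,7-bis(benzyloxy)-3-[2,4-bis(benzyloxy)-3-iodo-5-methoxyphenyl]-4H-chromen-4-one, via 2-methoxyisoflavanone 10 (not isolated)
Conditions: HCl (10% aq., catalytic), MeOH/THF, 50 °C
Reagents that add atoms: none
Why: Acid-catalysed acetal exchange and elimination; the acetal ionises to an oxocarbenium ion, the ring-A phenol closes the six-membered ring C (6-exo-trig attack on the oxocarbenium carbon) to give 10, and loss of the second methanol through the enol gives the aromatic pyranone, erasing both stereocentres of 10; no acid-sensitive side chain is present yet.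

Step 7
Reactants: 11 5,7-bis(benzyloxy)-3-[2,4-bis(benzyloxy)-3-iodo-5-methoxyphenyl]-4H-chromen-4-one; 12 2-methylbut-3-yn-2-ol
Product: 13 5,7-bis(benzyloxy)-3-[2,4-bis(benzyloxy)-3-(3-hydroxy-3-methylbut-1-yn-1-yl)-5-methoxyphenyl]-4H-chromen-4-one
Conditions: Pd(PPh3)2Cl2 (5 mol %), CuI (5 mol %), Et3N, DMF, 70 °C
Reagents that add atoms: none
Why: Sonogashira coupling of an aryl iodide with a terminal alkyne that brings all five chain carbons and the tertiary alcohol; the free tertiary hydroxyl is tolerated, and a tertiary amine base cannot add to C2 of ring C.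

Step 8
Reactants: 13 5,7-bis(benzyloxy)-3-[2,4-bis(benzyloxy)-3-(3-hydroxy-3-methylbut-1-yn-1-yl)-5-methoxyphenyl]-4H-chromen-4-one
Product: 14 5,7-dihydroxy-3-[2,4-dihydroxy-3-(3-hydroxy-3-methylbutyl)-5-methoxyphenyl]-4H-chromen-4-one
Conditions: H2 (1 atm), 10% Pd/C, THF/MeOH, rt, stopped after uptake of six equivalents
Reagents that add atoms: none
Why: Heterogeneous hydrogenation saturates the triple bond and hydrogenolysis cleaves the four benzyl ethers in one neutral operation, so the tertiary alcohol never meets acid beside a free phenol and the methyl ether is untouched; the conjugated C2=C3 bond of the vinylogous ester reduces much more slowly.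

## Compound list

1 | 2,4-dihydroxy-5-methoxybenzaldehyde | COc1cc(C=O)c(O)cc1O | starting material
2 | 2,4-dihydroxy-3-iodo-5-methoxybenzaldehyde | COc1cc(C=O)c(O)c(I)c1O | intermediate
3 | 2,4-bis(benzyloxy)-3-iodo-5-methoxybenzaldehyde | COc1cc(C=O)c(OCc2ccccc2)c(I)c1OCc1ccccc1 | intermediate
4 | 1-(2,4,6-trihydroxyphenyl)ethanone | CC(=O)c1c(O)cc(O)cc1O | starting material
5 | 1-[2,4-bis(benzyloxy)-6-hydroxyphenyl]ethanone | CC(=O)c1c(O)cc(OCc2ccccc2)cc1OCc1ccccc1 | intermediate
6 | 1-[2,4-bis(benzyloxy)-6-hydroxyphenyl]-3-[2,4-bis(benzyloxy)-3-iodo-5-methoxyphenyl]-3-hydroxypropan-1-one (racemic aldol adduct) | COc1cc(C(O)CC(=O)c2c(O)cc(OCc3ccccc3)cc2OCc2ccccc2)c(OCc2ccccc2)c(I)c1OCc1ccccc1 | intermediate (not isolated)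
7 | (E)-1-[2,4-bis(benzyloxy)-6-hydroxyphenyl]-3-[2,4-bis(benzyloxy)-3-iodo-5-methoxyphenyl]prop-2-en-1-one | COc1cc(/C=C/C(=O)c2c(O)cc(OCc3ccccc3)cc2OCc2ccccc2)c(OCc2ccccc2)c(I)c1OCc1ccccc1 | intermediate
8 | rel-(2R,3R)-[1-(2,4-bis(benzyloxy)-6-hydroxyphenyl)-3-(2,4-bis(benzyloxy)-3-iodo-5-methoxyphenyl)-3-methoxy-1-oxopropan-2-yl]thallium dinitrate (racemic anti adduct, trivalent thallium) | O=C([C@H]([Tl](O[N+](=O)[O-])O[N+](=O)[O-])[C@H](OC)c1cc(OC)c(OCc2ccccc2)c(I)c1OCc1ccccc1)c1c(O)cc(OCc2ccccc2)cc1OCc1ccccc1 | intermediate (not isolated)
9 | 1-[2,4-bis(benzyloxy)-6-hydroxyphenyl]-2-[2,4-bis(benzyloxy)-3-iodo-5-methoxyphenyl]-3,3-dimethoxypropan-1-one (racemic) | COc1cc(C(C(OC)OC)C(=O)c2c(O)cc(OCc3ccccc3)cc2OCc2ccccc2)c(OCc2ccccc2)c(I)c1OCc1ccccc1 | intermediate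
10 | 5,7-bis(benzyloxy)-3-[2,4-bis(benzyloxy)-3-iodo-5-methoxyphenyl]-2-methoxy-2,3-dihydro-4H-chromen-4-one (mixture of racemic diastereomers) | COc1cc(C2C(OC)Oc3cc(OCc4ccccc4)cc(OCc4ccccc4)c3C2=O)c(OCc2ccccc2)c(I)c1OCc1ccccc1 | intermediate (not isolated)
11 | 5,7-bis(benzyloxy)-3-[2,4-bis(benzyloxy)-3-iodo-5-methoxyphenyl]-4H-chromen-4-one | COc1cc(-c2coc3cc(OCc4ccccc4)cc(OCc4ccccc4)c3c2=O)c(OCc2ccccc2)c(I)c1OCc1ccccc1 | intermediate
12 | 2-methylbut-3-yn-2-ol | CC(C)(O)C#C | starting material
13 | 5,7-bis(benzyloxy)-3-[2,4-bis(benzyloxy)-3-(3-hydroxy-3-methylbut-1-yn-1-yl)-5-methoxyphenyl]-4H-chromen-4-one | COc1cc(-c2coc3cc(OCc4ccccc4)cc(OCc4ccccc4)c3c2=O)c(OCc2ccccc2)c(C#CC(C)(C)O)c1OCc1ccccc1 | intermediate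
14 | 5,7-dihydroxy-3-[2,4-dihydroxy-3-(3-hydroxy-3-methylbutyl)-5-methoxyphenyl]-4H-chromen-4-one | COc1cc(-c2coc3cc(O)cc(O)c3c2=O)c(O)c(CCC(C)(C)O)c1O | target

## Step count and least certain steps

Total step count: 8. Longest linear sequence: 7 steps (steps 1, 2, 4, 5, 6, 7, 8, from 1 to 14).

Step 5 (key step). The most likely failure is diversion of the organothallium intermediate: attack of the ring-A phenol oxygen on the activated double bond (oxidative cyclisation instead of aryl migration), or one-electron oxidation and thallation of the very electron-rich ring B. Poor solubility of the tetrabenzyl chalcone in the alcohol would slow oxythallation and let these paths gain. The fallback replaces the oxidative 1,2-aryl shift by a non-oxidative 1,2-acyl shift and sets out from 7: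
- The chelated phenol is benzylated (BnBr, K2CO3, DMF, 70 °C) to (E)-3-[2,4-bis(benzyloxy)-3-iodo-5-methoxyphenyl]-1-[2,4,6-tris(benzyloxy)phenyl]prop-2-en-1-one F1.
- Weitz–Scheffer epoxidation (H2O2, NaOH, MeOH/THF, 0 °C) should give trans-[3-(2,4-bis(benzyloxy)-3-iodo-5-methoxyphenyl)oxiran-2-yl][2,4,6-tris(benzyloxy)phenyl]methanone F2.
- BF3·OEt2 in CH2Cl2 at 0 °C opens the epoxide at the benzylic carbon and the aroyl group migrates (Meinwald-type rearrangement) to 2-[2,4-bis(benzyloxy)-3-iodo-5-methoxyphenyl]-3-oxo-3-[2,4,6-tris(benzyloxy)phenyl]propanal F3, which already has the isoflavone skeleton.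
- BCl3 (CH2Cl2, −78 °C) removes one of the two equivalent benzyl groups ortho to the ketone under chelation control. The freed phenol closes onto the formyl group and loses water on acidic work-up, which returns the route at 11.

Step 7. Oxidative addition of zerovalent palladium into the C3'–I bond is slowed by the two ortho benzyloxy groups and the electron-rich ring, so copper-mediated oxidative dimerisation of 12 and hydrodeiodination of 11 can outrun the coupling. The fallback sets out from 11 and uses a copper-free Heck reaction with commercial 2-methylbut-3-en-2-ol (Pd(OAc)2, Bu4NCl, NaHCO3, DMF, 90 °C). The carbinol carbon has no hydrogen, so β-hydride elimination can only give (E)-5,7-bis(benzyloxy)-3-[2,4-bis(benzyloxy)-3-(3-hydroxy-3-methylbut-1-en-1-yl)-5-methoxyphenyl]-4H-chromen-4-one F4. Hydrogenation under the conditions of step 8 then saturates the alkene and removes the benzyl groups, and the route is rejoined at 14.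

Step 8. Chemoselectivity on the catalyst surface may be lost: the C2=C3 bond of ring C may be saturated, or the propargylic C–O bond hydrogenolysed before the triple bond is reduced. Slow cleavage of the two hindered benzyl ethers on ring B lengthens the exposure. The fallback separates the two reductions and sets out from 13:
- Diimide generated in the flask (p-toluenesulfonyl hydrazide, NaOAc, DME/H2O, reflux) reduces only the unpolarised triple bond and should give 5,7-bis(benzyloxy)-3-[2,4-bis(benzyloxy)-3-(3-hydroxy-3-methylbutyl)-5-methoxyphenyl]-4H-chromen-4-one F5.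
- Catalytic transfer hydrogenolysis (Pd(OH)2/C, cyclohexa-1,4-diene, EtOH/THF, rt), which spares the chromenone double bond, then removes the benzyl groups and comes back to the route at 14.

Step 3. Over-alkylation to the tribenzyl ether, and C-benzylation of the phloroglucinol ring, can erode the selective dibenzylation. The fallback sets out from 4: exhaustive O-benzylation (BnBr 3.5 equiv, K2CO3, DMF, 80 °C) gives 1-[2,4,6-tris(benzyloxy)phenyl]ethanone F6. Chelation-controlled removal of one ortho benzyl group with BCl3 (1 equiv, CH2Cl2, −78 °C) then returns the route at 5.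

## Further compounds

F1 | step 5 | (E)-3-[2,4-bis(benzyloxy)-3-iodo-5-methoxyphenyl]-1-[2,4,6-tris(benzyloxy)phenyl]prop-2-en-1-one | O=C(/C=C/c1cc(OC)c(OCc2ccccc2)c(I)c1OCc1ccccc1)c1c(OCc2ccccc2)cc(OCc2ccccc2)cc1OCc1ccccc1
F2 | step 5 | trans-[3-(2,4-bis(benzyloxy)-3-iodo-5-methoxyphenyl)oxiran-2-yl][2,4,6-tris(benzyloxy)phenyl]methanone (racemic, rel-(2R,3S)) | O=C([C@H]1O[C@@H]1c1cc(OC)c(OCc2ccccc2)c(I)c1OCc1ccccc1)c1c(OCc2ccccc2)cc(OCc2ccccc2)cc1OCc1ccccc1
F3 | step 5 | 2-[2,4-bis(benzyloxy)-3-iodo-5-methoxyphenyl]-3-oxo-3-[2,4,6-tris(benzyloxy)phenyl]propanal (racemic, enolisable) | O=CC(C(=O)c1c(OCc2ccccc2)cc(OCc2ccccc2)cc1OCc1ccccc1)c1cc(OC)c(OCc2ccccc2)c(I)c1OCc1ccccc1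
F4 | step 7 | (E)-5,7-bis(benzyloxy)-3-[2,4-bis(benzyloxy)-3-(3-hydroxy-3-methylbut-1-en-1-yl)-5-methoxyphenyl]-4H-chromen-4-one | COc1cc(-c2coc3cc(OCc4ccccc4)cc(OCc4ccccc4)c3c2=O)c(OCc2ccccc2)c(/C=C/C(C)(C)O)c1OCc1ccccc1
F5 | step 8 | 5,7-bis(benzyloxy)-3-[2,4-bis(benzyloxy)-3-(3-hydroxy-3-methylbutyl)-5-methoxyphenyl]-4H-chromen-4-one | COc1cc(-c2coc3cc(OCc4ccccc4)cc(OCc4ccccc4)c3c2=O)c(OCc2ccccc2)c(CCC(C)(C)O)c1OCc1ccccc1
F6 | step 3 | 1-[2,4,6-tris(benzyloxy)phenyl]ethanone | CC(=O)c1c(OCc2ccccc2)cc(OCc2ccccc2)cc1OCc1ccccc1
A1 | alternative 1 | 5,7-bis(benzyloxy)-3-iodo-4H-chromen-4-one | O=c1c(I)coc2cc(OCc3ccccc3)cc(OCc3ccccc3)c12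
A2 | alternative 1 | 2-[2,4-bis(benzyloxy)-3-(3-hydroxy-3-methylbutyl)-5-methoxyphenyl]-4,4,5,5-tetramethyl-1,3,2-dioxaborolane | COc1cc(B2OC(C)(C)C(C)(C)O2)c(OCc2ccccc2)c(CCC(C)(C)O)c1OCc1ccccc1
A3 | alternative 2 | 3,5-bis(benzyloxy)-2-(trimethylsilyl)phenyl trifluoromethanesulfonate | C[Si](C)(C)c1c(OCc2ccccc2)cc(OCc2ccccc2)cc1OS(=O)(=O)C(F)(F)F
A4 | alternative 2 | (E)-2-[2,4-bis(benzyloxy)-3-iodo-5-methoxyphenyl]-3-methoxyprop-2-enoic acid | CO/C=C(/C(=O)O)c1cc(OC)c(OCc2ccccc2)c(I)c1OCc1ccccc1
A5 | alternative 3 | 5,7-bis(benzyloxy)-3-ethynyl-4H-chromen-4-one | C#Cc1coc2cc(OCc3ccccc3)cc(OCc3ccccc3)c2c1=O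
A6 | alternative 3 | pentacarbonyl[(2Z)-2,6-bis(benzyloxy)-1-methoxy-6-methylhept-2-en-1-ylidene]chromium, (CO)5Cr=C(OMe)C(OBn)=CHCH2CH2C(CH3)2OBn | COC(=[Cr](=C=O)(=C=O)(=C=O)(=C=O)=C=O)/C(OCc1ccccc1)=C/CCC(C)(C)OCc1ccccc1
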